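**Assumption:** the target has no stereocentre (it is achiral), so "single enantiomer" calls for no stereocontrol and the SMILES carry no stereo descriptors.

## Retrosynthetic overview

1. Mallopallidol 13 is cut at the ArCH2–Ar' bond: Michael addition of C-8 of chromanone 11 to the ortho-quinone methide 12, released from Mannich base 8.
2. 8 comes from the acylphloroglucinol monomethyl ether 6 by a Mannich reaction with Eschenmoser's salt 7.
3. 6 and 11 both come from 3,5-dimethoxy-4-methylphenol 3: 6 by ortho-acylation with isobutyric acid 4 and chelation-controlled mono-demethylation; 11 by acylation/oxa-Michael annulation with 3,3-dimethylacrylic acid 9 and demethylation.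
4. 3 comes from 2,6-dimethoxytoluene 1 by sterically controlled C–H borylation/oxidation; its single free OH, para to the C-methyl, fixes the regiochemistry of both fragments.
5. Only one ring is built (the pyranone ring of 11, step 5); both benzene rings are bought.

## Route

**Step 1**
Reactants: 1 2,6-dimethoxytoluene
Product: 3 3,5-dimethoxy-4-methylphenol, via aryl pinacol boronate 2 (not isolated)
Conditions: [Ir(OMe)(cod)]2 (1 mol %), 4,4'-di-tert-butyl-2,2'-bipyridine (2 mol %), B2pin2 (0.6 equiv), THF, 80 °C; then Oxone (2KHSO5·KHSO4·K2SO4), acetone/H2O, rt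
Reagents that add atoms: bis(pinacolato)diboron, CC1(C)OB(OC1(C)C)B1OC(C)(C)C(C)(C)O1 (the Bpin group of 2); potassium peroxymonosulfate of Oxone, [K+].[O-]S(=O)(=O)OO (the phenol oxygen of 3)
Why: Iridium-catalysed C–H borylation is sterically controlled and goes only to C-4 of 1, the one aromatic C–H with no ortho substituent, and the C–B bond is then oxidised in the same pot to C–OH at the same carbon (one-pot borylation/oxidation); no stereocentre is formed.

**Step 2**
Reactants: 3 3,5-dimethoxy-4-methylphenol; 4 isobutyric acid
Product: 5 1-(6-hydroxy-2,4-dimethoxy-3-methylphenyl)-2-methylpropan-1-one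
Conditions: BF3·OEt2 (as solvent), 90 °C, 3 h; then aq. NaOAc
Reagents that add atoms: none
Why: BF3-promoted Friedel–Crafts (Nencki-type) acylation of the electron-rich phenol goes ortho to the OH at one of the two symmetry-equivalent free positions (para is blocked by the methyl), so only one ketone can form; no stereocentre.

**Step 3**
Reactants: 5 1-(6-hydroxy-2,4-dimethoxy-3-methylphenyl)-2-methylpropan-1-one
Product: 6 1-(2,6-dihydroxy-4-methoxy-3-methylphenyl)-2-methylpropan-1-one
Conditions: BCl3 (2.5 equiv), CH2Cl2, −78 °C → 0 °C; then H2O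
Reagents that add atoms: none
Why: BCl3 chelates between the ketone and the flanking methoxy group and cleaves only that ortho methyl ether (chelation-controlled Lewis-acid demethylation), leaving the para OMe that the target needs; no stereocentre.

**Step 4**
Reactants: 6 1-(2,6-dihydroxy-4-methoxy-3-methylphenyl)-2-methylpropan-1-one; 7 N,N-dimethylmethyleneiminium iodide (Eschenmoser's salt)
Product: 8 1-{3-[(dimethylamino)methyl]-2,6-dihydroxy-4-methoxy-5-methylphenyl}-2-methylpropan-1-one
Conditions: 7 (1.1 equiv), Et3N (1.1 equiv), CH2Cl2, 0 °C → rt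
Reagents that add atoms: none
Why: Mannich reaction in which the preformed iminium ion attacks the only free aromatic carbon of 6, ortho to a phenolic OH, to give the ortho-hydroxybenzylamine; no stereocentre.

**Step 5**
Reactants: 3 3,5-dimethoxy-4-methylphenol; 9 3,3-dimethylacrylic acid (3-methylbut-2-enoic acid)
Product: 10 5,7-dimethoxy-2,2,6-trimethyl-2,3-dihydro-4H-chromen-4-one
Conditions: P2O5 in MeSO3H (Eaton's reagent), 70 °C, 1–2 h
Reagents that add atoms: none
Why: Friedel–Crafts acylation ortho to the only free OH followed by intramolecular oxa-Michael addition of that OH to the enone closes the 2,2-dimethylchromanone ring; because the ring oxygen is the one para to the C-methyl, the methyl ends at C-6 and C-8 stays free; no stereocentre.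

**Step 6**
Reactants: 10 5,7-dimethoxy-2,2,6-trimethyl-2,3-dihydro-4H-chromen-4-one
Product: 11 5,7-dihydroxy-2,2,6-trimethyl-2,3-dihydro-4H-chromen-4-one
Conditions: BBr3 (5 equiv), CH2Cl2, −78 °C → rt, 12 h; then ice/H2O
Reagents that add atoms: none
Why: BBr3 cleaves both aryl methyl ethers (Lewis-acid ether cleavage, the 5-OMe helped by chelation to the ketone), while the ring oxygen is a deactivated vinylogous-ester oxygen and should stay intact; no stereocentre.

**Step 7**
Reactants: 8 1-{3-[(dimethylamino)methyl]-2,6-dihydroxy-4-methoxy-5-methylphenyl}-2-methylpropan-1-one; 11 5,7-dihydroxy-2,2,6-trimethyl-2,3-dihydro-4H-chromen-4-one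
Product: 13 mallopallidol, via ortho-quinone methide 12 (not isolated)
Conditions: 8 (1.0 equiv), 11 (1.2 equiv), toluene, 110 °C, slow N2 sweep, 8 h
Reagents that add atoms: none
Why: Thermal loss of Me2NH from the ortho-hydroxybenzylamine gives ortho-quinone methide 12, and C-8 of 11 (the enol carbon ortho to the acidic 7-OH and the only free ring position) adds to its exocyclic CH2 in a Michael addition, after which both rings rearomatise; no stereocentre.

## Compound list

1 | 2,6-dimethoxytoluene (1,3-dimethoxy-2-methylbenzene) | COc1cccc(OC)c1C | starting material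
2 | 2-(3,5-dimethoxy-4-methylphenyl)-4,4,5,5-tetramethyl-1,3,2-dioxaborolane | COc1cc(B2OC(C)(C)C(C)(C)O2)cc(OC)c1C | intermediate
3 | 3,5-dimethoxy-4-methylphenol | COc1cc(O)cc(OC)c1C | intermediate
4 | isobutyric acid (2-methylpropanoic acid) | CC(C)C(=O)O | starting material
5 | 1-(6-hydroxy-2,4-dimethoxy-3-methylphenyl)-2-methylpropan-1-one | CC(C)C(=O)c1c(O)cc(OC)c(C)c1OC | intermediate
6 | 1-(2,6-dihydroxy-4-methoxy-3-methylphenyl)-2-methylpropan-1-one | CC(C)C(=O)c1c(O)cc(OC)c(C)c1O | intermediate
7 | N,N-dimethylmethyleneiminium iodide (Eschenmoser's salt) | C=[N+](C)C.[I-] | starting material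
8 | 1-{3-[(dimethylamino)methyl]-2,6-dihydroxy-4-methoxy-5-methylphenyl}-2-methylpropan-1-one | CC(C)C(=O)c1c(O)c(CN(C)C)c(OC)c(C)c1O | intermediate
9 | 3,3-dimethylacrylic acid (3-methylbut-2-enoic acid) | CC(C)=CC(=O)O | starting material
10 | 5,7-dimethoxy-2,2,6-trimethyl-2,3-dihydro-4H-chromen-4-one | COc1cc2OC(C)(C)CC(=O)c2c(OC)c1C | intermediate
11 | 5,7-dihydroxy-2,2,6-trimethyl-2,3-dihydro-4H-chromen-4-one | Cc1c(O)cc2OC(C)(C)CC(=O)c2c1O | intermediate
12 | 3-hydroxy-5-methoxy-4-methyl-6-methylidene-2-(2-methylpropanoyl)cyclohexa-2,4-dien-1-one (ortho-quinone methide) | CC(C)C(=O)C1=C(O)C(C)=C(OC)C(=C)C1=O | intermediate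
13 | mallopallidol, 8-{[2,4-dihydroxy-6-methoxy-5-methyl-3-(2-methylpropanoyl)phenyl]methyl}-5,7-dihydroxy-2,2,6-trimethyl-2,3-dihydro-4H-chromen-4-one (achiral) | COc1c(C)c(O)c(C(=O)C(C)C)c(O)c1Cc1c(O)c(C)c(O)c2c1OC(C)(C)CC2=O | target

## Step count and risks

Total step count: 7. Longest linear sequence: 5 steps (steps 1, 2, 3, 4, 7); the chromanone branch is 4 steps (1, 5, 6, 7).

**Three steps most likely to fail**

Step 7 (coupling). The ortho-quinone methide may form sluggishly from 8, whose reacting OH is hydrogen-bonded, and the diarylmethane product can fragment and scramble to symmetric dimers if heated too long with amine present. The fallback reverses the roles of the partners. It sets out from 11, which is aminomethylated with 7 (Et3N, CH2Cl2, rt) at its only free ring carbon to give 8-[(dimethylamino)methyl]-5,7-dihydroxy-2,2,6-trimethyl-2,3-dihydro-4H-chromen-4-one F1. Its free, more acidic 7-OH lets Me2NH leave at 80–100 °C in 1,4-dioxane to give the ortho-quinone methide 5-hydroxy-2,2,6-trimethyl-8-methylidene-2,3-dihydro-4H-chromene-4,7(8H)-dione F2. This is trapped in a Michael addition by the only free ring carbon of 6, and the fallback comes back to the route at 13.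

Step 6 (double demethylation). BBr3 may stall at the 7-OMe, or may open the tertiary aryl–alkyl ether of the pyranone ring, after which re-closure could give the 8-methyl isomer. The fallback does the two cleavages by different mechanisms. It sets out from 10, which with BCl3 (CH2Cl2, −78 → 0 °C) loses only the chelated methyl group to give 5-hydroxy-7-methoxy-2,2,6-trimethyl-2,3-dihydro-4H-chromen-4-one F3. The remaining para methyl ether is then removed by SN2 attack of NaSEt in DMF at 120 °C; under these basic conditions the substrate is a phenoxide, which disfavours ring opening. The fallback comes back to the route at 11.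

Step 5 (one-pot chromanone formation). In hot MeSO3H/P2O5 the phenol can instead be C-alkylated and lactonised to a 4,4-dimethyldihydrocoumarin, or be sulfonylated. The fallback builds the ring by an aldol condensation. It sets out from 3, which is acetylated ortho to the OH with acetic acid in BF3·OEt2 at 90 °C to give 1-(6-hydroxy-2,4-dimethoxy-3-methylphenyl)ethan-1-one F4. Kabbe condensation of this with acetone and pyrrolidine in EtOH at reflux (enamine aldol condensation, then oxa-Michael closure by the single free OH) comes back to the route at 10.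

## Further compounds

F1 | step 7 | 8-[(dimethylamino)methyl]-5,7-dihydroxy-2,2,6-trimethyl-2,3-dihydro-4H-chromen-4-one | Cc1c(O)c(CN(C)C)c2OC(C)(C)CC(=O)c2c1O
F2 | step 7 | 5-hydroxy-2,2,6-trimethyl-8-methylidene-2,3-dihydro-4H-chromene-4,7(8H)-dione | C=C1C(=O)C(C)=C(O)C2=C1OC(C)(C)CC2=O
F3 | step 6 | 5-hydroxy-7-methoxy-2,2,6-trimethyl-2,3-dihydro-4H-chromen-4-one | COc1cc2OC(C)(C)CC(=O)c2c(O)c1C
F4 | step 5 | 1-(6-hydroxy-2,4-dimethoxy-3-methylphenyl)ethan-1-one | CC(=O)c1c(O)cc(OC)c(C)c1OC
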